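Count turnovers.

| flask | substrate | free catalyst | temperature | remark | time |
|---|---|---|---|---|---|
| Saturday's | 1.5 M | 19 mM | 75 °C | run made earlier |  |
| Friday's | 1.5 M | 28 mM | 110 °C | run made earlier |  |
| Sunday's | 0.75 M | 38 mM | 75 °C | run made earlier |  |
| violet | 1.5 M | 38 mM | 80 °C |  | 40 h |
| green | 1.5 M | 38 mM |  | at 140 °C until 20 h, from then on at 80 °C | 40 h |
| blue | 1.5 M | 38 mM | 110 °C |  | 40 h |
| ochre | 1.5 M | 38 mM | 140 °C |  | 40 h |

| run | time / h | target / % | isomer of the product / % |
|---|---|---|---|
| Saturday's | 4.00 | 2.6 | 0 |
| Saturday's | 12.0 | 8.6 | 0.8 |
| Saturday's | 20.0 | 12.2 | 1.9 |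
| Saturday's | 30.0 | 16.5 | 2.5 |
| Friday's | 0.500 | 4.3 | 0.1 |
| Friday's | 1.33 | 9.3 | 0.4 |
| Friday's | 3.00 | 14.3 | 2.8 |
| Friday's | 6.00 | 17.0 | 3.4 |
| Sunday's | 2.50 | 4.4 | 0 |
| Sunday's | 6.00 | 8.6 | 1.1 |
| Sunday's | 15.0 | 18.0 | 1.5 |
| Sunday's | 30.0 | 27.5 | 5.4 |

(each reading ± 0.5 percentage points)

* the best flask by share of target in all that became target or isomer of the product or uncatalysed product; "all alike" if 1.5 percentage points covers them all (violet / green / blue / ochre / all alike)
* share of target in all that became target or isomer of the product or uncatalysed product, violet
* share of target in all that became target or isomer of the product or uncatalysed product, green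
* share of target in all that became target or isomer of the product or uncatalysed product, blue
* share of target in all that became target or isomer of the product or uncatalysed product, ochre



**What do you count?** Friday's last reading gives 10.9: that is the turnover count (the turnover number), target plus isomer of the product made, in moles per mole of free catalyst charged.

**Is Friday's flask still working?** Barely. It made 4.71 h⁻¹ up to its first reading and 0.589 h⁻¹ between its last two, which is slower. Its charge allowed 53.6 turnovers.

**And the cold run?** Saturday's run reads 15.0, more than Friday's, and it still makes 0.387 h⁻¹ against 0.513 h⁻¹ at its first reading.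

**Carry Friday's count to blue.** At blue's charges it means 27.7% of the substrate passes through the catalyst, of which target is 23.1%.

**Weak spot: where is the remainder?** The readings don't say, because substrate was never read. If it waits as substrate, blue's share is 83.3%; if it all becomes uncatalysed product, the share is 23.1%. Blue runs 40 h, longer than Friday's last reading, so my own reckoning commits to the low figure.

**Violet?** Saturday's count, carried to violet's catalyst charge, estimates 33.0% target; that is an estimate and not a floor, since violet differs from Saturday's run in catalyst, temperature and time. It stands above my figure for blue, so I name violet best, with green and ochre, which start hotter, below blue.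

**The forecast?** It names green, with violet 77%, green 91% (range 78% to 96%), blue 84% and ochre 89%. Of the uncatalysed product it says “I assume it is small but grows with heat”. On blue it stands far above my 23.1%.

**The flasks give:** violet is best, with violet 49.1%, green 7.81%, blue 21.4% and ochre 9.06%.

    substrate + free catalyst → free catalyst + target (k = 0.660 M⁻¹ h⁻¹, Ea = 72.0 kJ mol⁻¹)
    2 free catalyst → spent catalyst (k = 0.300 M⁻¹ h⁻¹, Ea = 102 kJ mol⁻¹)
    target ⇌ isomer of the product (K = 0.320, k = 0.0390 h⁻¹, Ea = 116 kJ mol⁻¹, ΔH = −18.0 kJ mol⁻¹)
    substrate → uncatalysed product (k = 0.0110 h⁻¹, Ea = 125 kJ mol⁻¹)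
    (constants at 80 °C)

Blue ends with 74.4% uncatalysed product and 10.1 turnovers. Violet, at 40.0 h, counts 17.1 turnovers, with 25.1% uncatalysed product and 31.6% substrate left. The neighbouring flask is violet with 0.095 M free catalyst. Its count is 10.1, fewer than violet's, but on the larger charge that puts 64.2% of the substrate into target and isomer of the product. Uncatalysed product there is 18.3%, and the share of target is 59.9%.

Readings and results come from a simulation with made-up constants, noise included.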